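**Plan**

- Retrosynthesis: the two benzyl groups on ring B come off last. Ring A is then cut at C2'–C3', C4'–C5' and C1'–C2', giving an E-configured diazo enone ester of the ring B phenol and methoxyacetylene. The diazo carbon goes back to an acetyl CH3, the aryl ester C–O bond to phenol 5 and keto acid 11, and the alkene of 11 (later C1'–C6') to glyoxylic acid and an acetyl-stabilized ylide.
- Enabling feature: ring A carries the ester carbon on C1', OH on C2', H on C3', OMe on C4', H on C5' and pentyl on C6'. This is the meta-dioxygenated phenol that a vinylketene (C1', C2', C5', C6') and an alkoxyacetylene (C3', C4') assemble, so the methyl ether is placed by ring construction.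
- Forward order: ring B is bought as olivetolic acid and masked (steps 1–4). The open-chain keto acid is made by ylide acylation and Wittig reaction (steps 5–6) and joined to ring B as the aryl ester (step 7). Diazo transfer (step 8) and benzannulation with methoxyacetylene (steps 9–10) build ring A on the finished ester link, and hydrogenolysis ends the route (step 11).
- Stereochemistry: the target has no stereocentre. The only stereo-element on the way is the E alkene of 11, set in the Wittig step and needed until ring A is closed.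

Key step: step 10

Remark: methoxyacetylene boils near room temperature and is not relied on as a catalogue item, so it is made in step 9; reagents that only deliver protecting groups or are consumed carry no number and are named on the reagent lines.

**Route**

Step 1
Reactants: 1 olivetolic acid
Product: 2 benzyl 2,4-dihydroxy-6-pentylbenzoate
Conditions: BnBr (1.05 equiv), KHCO3, DMF, rt
Reagents that add atoms: benzyl bromide, BrCc1ccccc1
Why: Carboxylate O-alkylation (SN2); hydrogencarbonate deprotonates only the acid, so neither phenol is benzylated, and room temperature avoids decarboxylation of the β-resorcylic acid.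

Step 2
Reactants: 2 benzyl 2,4-dihydroxy-6-pentylbenzoate
Product: 3 benzyl 2-hydroxy-6-pentyl-4-[(triisopropylsilyl)oxy]benzoate
Conditions: iPr3SiCl, imidazole, DMF, 0 °C to rt
Reagents that add atoms: chlorotriisopropylsilane, CC(C)[Si](Cl)(C(C)C)C(C)C
Why: Phenol silylation; the 2-OH is hydrogen-bonded to the ester carbonyl and shielded by it, so the bulky silyl chloride should take only the free 4-OH.

Step 3
Reactants: 3 benzyl 2-hydroxy-6-pentyl-4-[(triisopropylsilyl)oxy]benzoate
Product: 4 benzyl 2-(benzyloxy)-6-pentyl-4-[(triisopropylsilyl)oxy]benzoate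
Conditions: BnOH, PPh3, DIAD, THF, 0 °C to rt
Reagents that add atoms: benzyl alcohol, OCc1ccccc1
Why: Mitsunobu etherification; the chelated phenol is acidic enough to protonate the betaine and is benzylated under neutral conditions that leave the aryl silyl ether alone.

Step 4
Reactants: 4 benzyl 2-(benzyloxy)-6-pentyl-4-[(triisopropylsilyl)oxy]benzoate
Product: 5 benzyl 2-(benzyloxy)-4-hydroxy-6-pentylbenzoate
Conditions: Bu4NF, AcOH, THF, 0 °C
Reagents that add atoms: none
Why: Fluoride-driven cleavage of an aryl silyl ether, buffered with acetic acid so that the phenoxide cannot attack the benzyl ester.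

Step 5
Reactants: 6 hexyltriphenylphosphonium bromide; 7 acetyl chloride
Product: 9 3-(triphenylphosphoranylidene)octan-2-one, via hexylidenetriphenylphosphorane 8 (not isolated)
Conditions: 6 (2 equiv), n-BuLi (2 equiv), THF, 0 °C; then 7 (1 equiv), −78 °C to rt
Reagents that add atoms: none
Why: C-acylation of a non-stabilized phosphorus ylide by an acid chloride; the second equivalent of 8 deprotonates the acylphosphonium salt (transylidation) to give the stabilized ylide.

Step 6
Reactants: 9 3-(triphenylphosphoranylidene)octan-2-one; 10 glyoxylic acid monohydrate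
Product: 11 (2E)-4-oxo-3-pentylpent-2-enoic acid
Conditions: THF, rt to 60 °C
Reagents that add atoms: none
Why: Wittig olefination of a stabilized, α-branched acyl ylide with the highly electrophilic aldehyde of glyoxylic acid; reversible addition should place the acetyl group trans to the carboxyl group, which sets the E alkene.

Step 7
Reactants: 11 (2E)-4-oxo-3-pentylpent-2-enoic acid; 5 benzyl 2-(benzyloxy)-4-hydroxy-6-pentylbenzoate
Product: 12 benzyl 2-(benzyloxy)-4-{[(2E)-4-oxo-3-pentylpent-2-enoyl]oxy}-6-pentylbenzoate
Conditions: DCC, DMAP (cat.), CH2Cl2, 0 °C to rt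
Reagents that add atoms: none
Why: Steglich esterification; the O-acylisourea hands the acyl group through the acylpyridinium ion to the unhindered 4-OH of 5, the only free hydroxyl present.

Step 8
Reactants: 12 benzyl 2-(benzyloxy)-4-{[(2E)-4-oxo-3-pentylpent-2-enoyl]oxy}-6-pentylbenzoate
Product: 14 benzyl 2-(benzyloxy)-4-{[(2E)-5-diazo-4-oxo-3-pentylpent-2-enoyl]oxy}-6-pentylbenzoate, via trifluoroacetyl diketone 13 (not isolated)
Conditions: LiN(SiMe3)2, THF, −78 °C; CF3CO2CH2CF3, −78 °C; aq. HCl work-up; then MsN3, Et3N, H2O (1 equiv), MeCN, rt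
Reagents that add atoms: methanesulfonyl azide, CS(=O)(=O)N=[N+]=[N-] (the two diazo nitrogens of 14); 2,2,2-trifluoroethyl trifluoroacetate, O=C(OCC(F)(F)F)C(F)(F)F (the CF3CO group of 13 only)
Why: Detrifluoroacetylative diazo transfer; kinetic deprotonation of the methyl ketone (its only enolizable α-position) and Claisen-type trifluoroacetylation activate the methyl carbon for Regitz diazo transfer, after which the trifluoroacetyl group leaves, and because no diazomethane meets the electron-poor alkene, pyrazoline formation is excluded.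

Step 9
Reactants: 15 2-chloro-1,1-dimethoxyethane
Product: 17 methoxyacetylene, via sodium methoxyacetylide 16 (not isolated)
Conditions: NaNH2 (3 equiv), liq. NH3, −33 °C; then cold sat. aq. NaCl, distil into ClCH2CH2Cl at −30 °C
Reagents that add atoms: none
Why: Twofold base-induced elimination (loss of HCl and of MeOH) from the chloroacetal gives the sodium acetylide, which is protonated and distilled off as a cold stock solution.

Step 10
Reactants: 14 benzyl 2-(benzyloxy)-4-{[(2E)-5-diazo-4-oxo-3-pentylpent-2-enoyl]oxy}-6-pentylbenzoate; 17 methoxyacetylene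
Product: 22 benzyl 2-(benzyloxy)-4-[(2-hydroxy-4-methoxy-6-pentylbenzoyl)oxy]-6-pentylbenzoate, via vinylketene 18 (not isolated), via 4-vinylcyclobutenone 19 (not isolated), via dienylketene 20 (not isolated), via cyclohexadienone tautomer 21 (not isolated)
Conditions: 17 (4 equiv), ClCH2CH2Cl, hν (365 nm), 5 °C, sealed Pyrex tube; then 80 °C
Reagents that add atoms: none
Why: Proposed new method: light of 365 nm expels N2 from 14 and the alkenyl group shifts to the carbene carbon (Wolff rearrangement) to give vinylketene 18, whose ketene C=C adds across methoxyacetylene in a polarized (2+2) step to give 19 (bonds C2'–C3' and C4'–C5'), and reversible 4-electron electrocyclic opening of 19 gives dienylketene 20. Ring A is closed by thermal 6-electron electrocyclization of 20 (bond C1'–C2'), and enolization of 21 gives the phenol. The closest known reaction type is the photochemical Wolff form of the Danheiser benzannulation of unsaturated diazo ketones with alkoxyalkynes; a vinylketene with an ester on its far alkene carbon has not been shown in it, but the ester should only make the ketene and the triene terminus more electrophilic, which favours both the (2+2) step and the ring closure. No stereocentre results, because the sp3 carbons of 19 and 21 are lost on aromatization. The regiochemistry needed (OMe on C4', para to the ester) follows from bonding of the unsubstituted, nucleophilic alkyne carbon to the ketene carbonyl carbon. The E alkene of 14 holds the ester carbonyl away from the ketene so that closure to a 2-pyranone cannot compete, and 365 nm is chosen because the aryl ester (photo-Fries) and the benzyl groups do not absorb there.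

Step 11
Reactants: 22 benzyl 2-(benzyloxy)-4-[(2-hydroxy-4-methoxy-6-pentylbenzoyl)oxy]-6-pentylbenzoate
Product: 23 perlatolic acid
Conditions: H2 (1 atm), 10% Pd/C, EtOAc, rt
Reagents that add atoms: none
Why: Catalytic hydrogenolysis of the benzyl ether and benzyl ester C–O bonds; the aryl ester between the rings and the aryl methyl ether are inert to H2 over Pd/C.

**Compound list**

1 | olivetolic acid (2,4-dihydroxy-6-pentylbenzoic acid) | CCCCCc1cc(O)cc(O)c1C(=O)O | starting material
2 | benzyl 2,4-dihydroxy-6-pentylbenzoate | CCCCCc1cc(O)cc(O)c1C(=O)OCc1ccccc1 | intermediate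
3 | benzyl 2-hydroxy-6-pentyl-4-[(triisopropylsilyl)oxy]benzoate | CCCCCc1cc(O[Si](C(C)C)(C(C)C)C(C)C)cc(O)c1C(=O)OCc1ccccc1 | intermediate
4 | benzyl 2-(benzyloxy)-6-pentyl-4-[(triisopropylsilyl)oxy]benzoate | CCCCCc1cc(O[Si](C(C)C)(C(C)C)C(C)C)cc(OCc2ccccc2)c1C(=O)OCc1ccccc1 | intermediate
5 | benzyl 2-(benzyloxy)-4-hydroxy-6-pentylbenzoate | CCCCCc1cc(O)cc(OCc2ccccc2)c1C(=O)OCc1ccccc1 | intermediate
6 | hexyltriphenylphosphonium bromide | CCCCCC[P+](c1ccccc1)(c1ccccc1)c1ccccc1.[Br-] | starting material
7 | acetyl chloride | CC(=O)Cl | starting material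
8 | hexylidenetriphenylphosphorane | CCCCCC=P(c1ccccc1)(c1ccccc1)c1ccccc1 | intermediate
9 | 3-(triphenylphosphoranylidene)octan-2-one | CCCCCC(C(C)=O)=P(c1ccccc1)(c1ccccc1)c1ccccc1 | intermediate
10 | glyoxylic acid monohydrate (2,2-dihydroxyacetic acid) | OC(O)C(=O)O | starting material
11 | (2E)-4-oxo-3-pentylpent-2-enoic acid | CC(=O)/C(CCCCC)=C/C(=O)O | intermediate
12 | benzyl 2-(benzyloxy)-4-{[(2E)-4-oxo-3-pentylpent-2-enoyl]oxy}-6-pentylbenzoate | CC(=O)/C(CCCCC)=C/C(=O)Oc1cc(OCc2ccccc2)c(C(=O)OCc2ccccc2)c(CCCCC)c1 | intermediate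
13 | benzyl 2-(benzyloxy)-6-pentyl-4-{[(2E)-7,7,7-trifluoro-4,6-dioxo-3-pentylhept-2-enoyl]oxy}benzoate | O=C(CC(=O)/C(CCCCC)=C/C(=O)Oc1cc(OCc2ccccc2)c(C(=O)OCc2ccccc2)c(CCCCC)c1)C(F)(F)F | intermediate
14 | benzyl 2-(benzyloxy)-4-{[(2E)-5-diazo-4-oxo-3-pentylpent-2-enoyl]oxy}-6-pentylbenzoate | [N-]=[N+]=CC(=O)/C(CCCCC)=C/C(=O)Oc1cc(OCc2ccccc2)c(C(=O)OCc2ccccc2)c(CCCCC)c1 | intermediate
15 | 2-chloro-1,1-dimethoxyethane (chloroacetaldehyde dimethyl acetal) | COC(CCl)OC | starting material
16 | sodium methoxyacetylide | COC#[C-].[Na+] | intermediate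
17 | methoxyacetylene | COC#C | intermediate
18 | benzyl 2-(benzyloxy)-4-{[(2E)-5-oxo-3-pentylpenta-2,4-dienoyl]oxy}-6-pentylbenzoate (vinylketene) | O=C=C/C(CCCCC)=C/C(=O)Oc1cc(OCc2ccccc2)c(C(=O)OCc2ccccc2)c(CCCCC)c1 | intermediate
19 | benzyl 2-(benzyloxy)-4-{[(2E)-3-(2-methoxy-4-oxocyclobut-2-en-1-yl)oct-2-enoyl]oxy}-6-pentylbenzoate (racemic) | COC1=CC(=O)C1/C(CCCCC)=C/C(=O)Oc1cc(OCc2ccccc2)c(C(=O)OCc2ccccc2)c(CCCCC)c1 | intermediate
20 | benzyl 2-(benzyloxy)-4-{[(2E,4E)-5-methoxy-7-oxo-3-pentylhepta-2,4,6-trienoyl]oxy}-6-pentylbenzoate (dienylketene) | O=C=C/C(OC)=C\C(CCCCC)=C\C(=O)Oc1cc(OCc2ccccc2)c(C(=O)OCc2ccccc2)c(CCCCC)c1 | intermediate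
21 | benzyl 2-(benzyloxy)-4-[(4-methoxy-2-oxo-6-pentylcyclohexa-3,5-diene-1-carbonyl)oxy]-6-pentylbenzoate (racemic) | CCCCCC1=CC(OC)=CC(=O)C1C(=O)Oc1cc(OCc2ccccc2)c(C(=O)OCc2ccccc2)c(CCCCC)c1 | intermediate
22 | benzyl 2-(benzyloxy)-4-[(2-hydroxy-4-methoxy-6-pentylbenzoyl)oxy]-6-pentylbenzoate | CCCCCc1cc(OC(=O)c2c(O)cc(OC)cc2CCCCC)cc(OCc2ccccc2)c1C(=O)OCc1ccccc1 | intermediate
23 | perlatolic acid (2-hydroxy-4-[(2-hydroxy-4-methoxy-6-pentylbenzoyl)oxy]-6-pentylbenzoic acid) | CCCCCc1cc(OC(=O)c2c(O)cc(OC)cc2CCCCC)cc(O)c1C(=O)O | target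

**Step count**

Total: 11 steps. Longest linear sequence: 8 steps (1, 2, 3, 4, 7, 8, 10, 11).

**Steps most likely to fail**

Step 10. Light may isomerize the E alkene of 14 or of the vinylketene, after which the ketene would close onto the ester carbonyl to a pyranone. Ketene intermediates may also be captured by the newly formed phenol, or the cyclobutenone may fail to open and close cleanly. The fallback abandons ring construction for a classical depside esterification and sets out from olivetolic acid 1. Treatment with MeI (2.2 equiv) and K2CO3 in acetone should methylate the acid and the free 4-OH but spare the chelated 2-OH, giving methyl 2-hydroxy-4-methoxy-6-pentylbenzoate F1. Benzylation (BnBr, K2CO3, DMF, 60 °C) would give methyl 2-(benzyloxy)-4-methoxy-6-pentylbenzoate F2. Saponification (KOH, aq. DMSO, 90 °C) would give 2-(benzyloxy)-4-methoxy-6-pentylbenzoic acid F3. Activation with trifluoroacetic anhydride in toluene in the presence of phenol 5 would give benzyl 2-(benzyloxy)-4-{[2-(benzyloxy)-4-methoxy-6-pentylbenzoyl]oxy}-6-pentylbenzoate F4. Hydrogenolysis (H2, Pd/C, EtOAc) of all three benzyl groups returns to the route at target 23.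

Step 8. The amide base or the cross-conjugated enolate may add to the doubly activated alkene, the aryl ester may transfer its acyl group, or γ-deprotonation may scramble the alkene geometry. The fallback reaches the same diazo ketone without a strong base and sets out from methyl ketone 12. Soft enolization (Me3SiOTf, Et3N, CH2Cl2, 0 °C) should give benzyl 2-(benzyloxy)-6-pentyl-4-({(2E)-3-pentyl-4-[(trimethylsilyl)oxy]penta-2,4-dienoyl}oxy)benzoate F5. Bromination at the terminal carbon with N-bromosuccinimide (THF, −78 °C) would give benzyl 2-(benzyloxy)-4-{[(2E)-5-bromo-4-oxo-3-pentylpent-2-enoyl]oxy}-6-pentylbenzoate F6. N,N'-Ditosylhydrazine and DBU (THF, 0 °C) would turn the bromomethyl ketone into the diazo ketone by alkylation and twofold sulfinate loss, returning to the route at 14.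

Step 6. The carboxylic acid may protonate the weakly nucleophilic, hindered ylide so that olefination stalls, or the E preference may erode. The fallback replaces the Wittig reaction by an acid-mediated aldol condensation and sets out from glyoxylic acid monohydrate 10. Heating with purchased octan-2-one in 85% H3PO4 at about 80 °C should engage the more substituted enol (C3 of the ketone) and, under thermodynamic control, give the open-chain E acid, returning to the route at 11. A Z isomer would appear as the cyclic hydroxybutenolide and could be separated. This fallback makes no compound beyond the list (none F0).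

**Further compounds**

F1 | step 10 | methyl 2-hydroxy-4-methoxy-6-pentylbenzoate | CCCCCc1cc(OC)cc(O)c1C(=O)OC
F2 | step 10 | methyl 2-(benzyloxy)-4-methoxy-6-pentylbenzoate | CCCCCc1cc(OC)cc(OCc2ccccc2)c1C(=O)OC
F3 | step 10 | 2-(benzyloxy)-4-methoxy-6-pentylbenzoic acid | CCCCCc1cc(OC)cc(OCc2ccccc2)c1C(=O)O
F4 | step 10 | benzyl 2-(benzyloxy)-4-{[2-(benzyloxy)-4-methoxy-6-pentylbenzoyl]oxy}-6-pentylbenzoate | CCCCCc1cc(OC(=O)c2c(OCc3ccccc3)cc(OC)cc2CCCCC)cc(OCc2ccccc2)c1C(=O)OCc1ccccc1
F5 | step 8 | benzyl 2-(benzyloxy)-6-pentyl-4-({(2E)-3-pentyl-4-[(trimethylsilyl)oxy]penta-2,4-dienoyl}oxy)benzoate | C=C(O[Si](C)(C)C)/C(CCCCC)=C/C(=O)Oc1cc(OCc2ccccc2)c(C(=O)OCc2ccccc2)c(CCCCC)c1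
F6 | step 8 | benzyl 2-(benzyloxy)-4-{[(2E)-5-bromo-4-oxo-3-pentylpent-2-enoyl]oxy}-6-pentylbenzoate | BrCC(=O)/C(CCCCC)=C/C(=O)Oc1cc(OCc2ccccc2)c(C(=O)OCc2ccccc2)c(CCCCC)c1
F0 | step 6 | none | none
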